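**Retrosynthetic overview**

1. The ester and the aryl ether are cut last: target 13 ⇒ ether alcohol 12 ⇒ cis-diol 10 + 7-bromocoumarin 11 (O-arylation of the primary hydroxyl, then acylation of the secondary one).
2. Enabling feature: the ring carbon bearing the ester oxygen and the ring CH bearing the CH2O arm are both bonded to the gem-dimethyl carbon and are cis. The carbinol oxygen and the CH2O carbon (raised to the carboxyl level) can therefore be tied into a γ-lactone, so 10 ⇒ bridged lactone 9 (a 6-oxabicyclo[3.2.1]oct-2-en-7-one).
3. Key disconnection: the cyclohexene bond between the methyl-bearing sp2 carbon and the lactone α-carbon (the CH of the CH2O arm) ⇒ monocyclic γ-lactone 7 with a (Z)-3-iodobut-2-enyl chain, closed by palladium-catalysed intramolecular enolate alkenylation.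
4. 7 ⇒ aldehyde 6 (Z-selective iodo-olefination) ⇒ allyl lactone 5 ⇒ aldehyde ester 2 (asymmetric allylboration sets the carbinol centre) ⇒ methyl 3,3-dimethylpent-4-enoate 1.
5. Ring order: temporary γ-lactone (step 2), cyclohexene (step 5), lactone opened again (step 6); the coumarin is bought as 11.

Key step: step 5

Remark: the facial sense of the allylboration in step 2 is assigned from the established behaviour of this reagent with aldehydes whose substituent outranks allyl (the reagent from (−)-α-pinene attacks the Re face).

**Step 1**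
Reactants: 1 methyl 3,3-dimethylpent-4-enoate
Product: 2 methyl 3,3-dimethyl-4-oxobutanoate
Conditions: O3, CH2Cl2, −78 °C; then PPh3, −78→23 °C
Reagents that add atoms: ozone, [O-][O+]=O
Why: Ozonolysis (Criegee mechanism) with reductive work-up should cleave the only C=C bond to the aldehyde, which has no α-hydrogen and cannot enolise; the ester is inert and no stereocentre is formed.

**Step 2**
Reactants: 2 methyl 3,3-dimethyl-4-oxobutanoate
Product: 5 (5R)-4,4-dimethyl-5-(prop-2-en-1-yl)oxolan-2-one, via borinate ester 3 (not isolated), via hydroxy ester 4 (not isolated)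
Conditions: (+)-Ipc2B(allyl) (from (−)-α-pinene, 1 M in pentane), Et2O, −78 °C; then NaOAc, 30% H2O2, 0→23 °C; then p-TsOH (cat.), CH2Cl2, 23 °C
Reagents that add atoms: (+)-B-allyldiisopinocampheylborane, C=CCB([C@H]1C[C@H]2C[C@@H]([C@@H]1C)C2(C)C)[C@H]1C[C@H]2C[C@@H]([C@@H]1C)C2(C)C
Why: Brown asymmetric allylboration through a closed chair (Zimmerman–Traxler) transition state should deliver allyl to the Re face of the α-quaternary aldehyde and so set the (R)-carbinol centre; oxidative cleavage of borinate 3 frees hydroxy ester 4, which should close to the γ-lactone under acid, helped by the gem-dimethyl group (Thorpe–Ingold effect).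

**Step 3**
Reactants: 5 (5R)-4,4-dimethyl-5-(prop-2-en-1-yl)oxolan-2-one
Product: 6 2-[(2R)-3,3-dimethyl-5-oxooxolan-2-yl]acetaldehyde
Conditions: O3, CH2Cl2, −78 °C; then PPh3, −78→23 °C; used crude
Reagents that add atoms: ozone, [O-][O+]=O
Why: Ozonolysis of the terminal alkene (Criegee mechanism, reductive work-up) should give the aldehyde one carbon shorter; the lactone and the carbinol centre are not touched.

**Step 4**
Reactants: 6 2-[(2R)-3,3-dimethyl-5-oxooxolan-2-yl]acetaldehyde
Product: 7 (5R)-5-[(2Z)-3-iodobut-2-en-1-yl]-4,4-dimethyloxolan-2-one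
Conditions: EtPPh3I, n-BuLi, THF, 23 °C; I2, −78 °C; NaN(SiMe3)2, −20 °C; then 6, −78→−20 °C
Reagents that add atoms: ethyltriphenylphosphonium iodide, CC[P+](c1ccccc1)(c1ccccc1)c1ccccc1.[I-]; iodine, II
Why: Stork–Zhao-type Wittig olefination with the α-iodo ylide Ph3P=C(I)CH3 made in the flask should give the trisubstituted vinyl iodide with iodine cis to the chain (Z), as is general for α-iodo ylides under kinetic control; at −78 °C addition to the aldehyde should outrun β-elimination of the lactone carboxylate.

**Step 5**
Reactants: 7 (5R)-5-[(2Z)-3-iodobut-2-en-1-yl]-4,4-dimethyloxolan-2-one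
Product: 9 (1S,5R)-2,8,8-trimethyl-6-oxabicyclo[3.2.1]oct-2-en-7-one, via lithium enolate 8 (not isolated)
Conditions: LiN(SiMe3)2 (1.1 equiv), THF, −78 °C; then Pd(P(t-Bu)3)2 (5 mol %), −78→23 °C, 0.02 M
Reagents that add atoms: none
Why: LiN(SiMe3)2 deprotonates the lactone α-CH2 to enolate 8, zerovalent palladium inserts into the C–I bond with retention of the Z geometry, the enolate displaces iodide on palladium to give a C-bound palladium enolate, and reductive elimination from this seven-membered palladacycle forms the bond between the enolate carbon and the methyl-bearing vinyl carbon. The closest known reaction type is the palladium-catalysed intramolecular α-alkenylation of ketone and ester enolates with vinyl halides, which is used to close bridged bicyclic carbonyl compounds. One ring closes, the six-membered carbocycle, exo with respect to the enolate C=C bond and with the vinyl C=C bond ending up endocyclic, so that it bridges the 1,3-positions of the γ-lactone as the 6-oxabicyclo[3.2.1]octene. The new stereocentre at the bridgehead α-carbon is controlled by the carbinol centre through the lactone tether: the three-atom chain can reach the enolate carbon only on the face to which it is attached, so only the cis-bridged product can form. The step needs control of ring size and alkene position, which the site of the C–I bond and the Z geometry fix (the E isomer cannot cyclise). It also needs freedom from second alkenylation, epimerisation and migration of the double bond into conjugation, which the product secures because its α-carbon is a bridgehead that cannot be enolised (Bredt's rule).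

**Step 6**
Reactants: 9 (1S,5R)-2,8,8-trimethyl-6-oxabicyclo[3.2.1]oct-2-en-7-one
Product: 10 (1R,5S)-5-(hydroxymethyl)-4,6,6-trimethylcyclohex-3-en-1-ol
Conditions: LiAlH4, THF, 0 °C; Fieser work-up
Reagents that add atoms: none
Why: Hydride reduction of the lactone should give the cis-diol without breaking a bond to either stereocentre; the aldehyde stage is reduced faster than it can enolise and the isolated trisubstituted alkene is inert.

**Step 7**
Reactants: 10 (1R,5S)-5-(hydroxymethyl)-4,6,6-trimethylcyclohex-3-en-1-ol; 11 7-bromo-2H-chromen-2-one (1.2 equiv)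
Product: 12 7-{[(1S,5R)-5-hydroxy-2,6,6-trimethylcyclohex-2-en-1-yl]methoxy}-2H-chromen-2-one
Conditions: [Pd(allyl)Cl]2 (2 mol %), RockPhos (5 mol %), Cs2CO3, toluene, 90 °C
Reagents that add atoms: none
Why: Palladium-catalysed C–O cross-coupling (Buchwald–Hartwig etherification) should arylate the primary alkoxide far faster than the neopentyl secondary one, with the bulky biaryl phosphine favouring C–O reductive elimination over β-hydride elimination; because the alcohol carbon is never activated, the cis-hydroxyl cannot close a bicyclic ether and no stereocentre is touched.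

**Step 8**
Reactants: 12 7-{[(1S,5R)-5-hydroxy-2,6,6-trimethylcyclohex-2-en-1-yl]methoxy}-2H-chromen-2-one
Product: 13 (1R,5S)-4,6,6-trimethyl-5-{[(2-oxo-2H-chromen-7-yl)oxy]methyl}cyclohex-3-en-1-yl 3-methylbutanoate
Conditions: isovaleryl chloride, pyridine, DMAP (cat.), CH2Cl2, 0→23 °C
Reagents that add atoms: 3-methylbutanoyl chloride (isovaleryl chloride), CC(C)CC(Cl)=O
Why: DMAP-catalysed acylation (nucleophilic catalysis through the N-acylpyridinium ion) should esterify the remaining hindered secondary alcohol with retention, since the carbinol C–O bond is not broken; the coumarin lactone and the aryl ether are stable to these conditions.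

**Compound list**

1 | methyl 3,3-dimethylpent-4-enoate | C=CC(C)(C)CC(=O)OC | starting material
2 | methyl 3,3-dimethyl-4-oxobutanoate | O=CC(C)(C)CC(=O)OC | intermediate
3 | methyl (4R)-4-[(diisopinocampheylboryl)oxy]-3,3-dimethylhept-6-enoate (borinate ester) | C=CC[C@@H](OB([C@H]1C[C@H]2C[C@@H]([C@@H]1C)C2(C)C)[C@H]1C[C@H]2C[C@@H]([C@@H]1C)C2(C)C)C(C)(C)CC(=O)OC | intermediate
4 | methyl (4R)-4-hydroxy-3,3-dimethylhept-6-enoate (hydroxy ester) | C=CC[C@@H](O)C(C)(C)CC(=O)OC | intermediate
5 | (5R)-4,4-dimethyl-5-(prop-2-en-1-yl)oxolan-2-one | C=CC[C@H]1OC(=O)CC1(C)C | intermediate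
6 | 2-[(2R)-3,3-dimethyl-5-oxooxolan-2-yl]acetaldehyde | O=CC[C@H]1OC(=O)CC1(C)C | intermediate
7 | (5R)-5-[(2Z)-3-iodobut-2-en-1-yl]-4,4-dimethyloxolan-2-one | C/C(I)=C/C[C@H]1OC(=O)CC1(C)C | intermediate
8 | lithium enolate of 7 | C/C(I)=C/C[C@H]1OC([O-])=CC1(C)C.[Li+] | intermediate
9 | (1S,5R)-2,8,8-trimethyl-6-oxabicyclo[3.2.1]oct-2-en-7-one | CC1=CC[C@H]2OC(=O)[C@@H]1C2(C)C | intermediate
10 | (1R,5S)-5-(hydroxymethyl)-4,6,6-trimethylcyclohex-3-en-1-ol | CC1=CC[C@@H](O)C(C)(C)[C@H]1CO | intermediate
11 | 7-bromo-2H-chromen-2-one (7-bromocoumarin) | O=c1ccc2ccc(Br)cc2o1 | starting material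
12 | 7-{[(1S,5R)-5-hydroxy-2,6,6-trimethylcyclohex-2-en-1-yl]methoxy}-2H-chromen-2-one | CC1=CC[C@@H](O)C(C)(C)[C@H]1COc1ccc2ccc(=O)oc2c1 | intermediate
13 | (1R,5S)-4,6,6-trimethyl-5-{[(2-oxo-2H-chromen-7-yl)oxy]methyl}cyclohex-3-en-1-yl 3-methylbutanoate (CNP0266015.1) | CC1=CC[C@@H](OC(=O)CC(C)C)C(C)(C)[C@H]1COc1ccc2ccc(=O)oc2c1 | target

**Step count and risks**

Total step count: 8. Longest linear sequence: 8 steps (1 → 13).

Steps most likely to fail:

Step 5. The lithium enolate may be used up by intermolecular Claisen condensation or by dehydroiodination of the vinyl iodide before the palladium enolate reductively eliminates. The fallback closes the same bond as a cross-electrophile coupling without strong base in the ring-closing event. It sets out from 7: enolate 8 is quenched at −78 °C with N-bromosuccinimide to give (5R)-3-bromo-5-[(2Z)-3-iodobut-2-en-1-yl]-4,4-dimethyloxolan-2-one F1 (both epimers at the brominated carbon). Nickel-catalysed intramolecular reductive coupling of its C–Br and C–I ends (NiBr2(dme), 4,4′-di-tert-butyl-2,2′-bipyridine, Zn, DMA, 23 °C) should then return to the route at 9, the tether again allowing only the cis-bridged product.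

Step 4. The iodo-ylide may give low conversion, erosion of Z selectivity, or base-induced β-elimination that opens the lactone. The fallback builds the haloalkene by a non-basic olefination followed by a stereoselective cross-coupling. It sets out from 6: CBr4/PPh3 (CH2Cl2, 0 °C, first stage of the Corey–Fuchs sequence) gives (5R)-5-(3,3-dibromoprop-2-en-1-yl)-4,4-dimethyloxolan-2-one F2. Trans-selective Negishi monomethylation (MeZnCl, PdCl2(DPEphos), THF, 23 °C) replaces the bromine trans to the chain and gives (5R)-5-[(2Z)-3-bromobut-2-en-1-yl]-4,4-dimethyloxolan-2-one F3. F3 is submitted as the vinyl bromide to the conditions of step 5 and comes back to the route at 9.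

Step 7. β-Hydride elimination from the palladium alkoxide (with reduction of the aryl bromide) or alkoxide attack on the coumarin lactone at 90 °C may hold conversion low. The fallback differentiates the hydroxyls by protection and forms the ether by alcohol activation only after the secondary oxygen is acylated, so that no bicyclic ether can form. It sets out from 10: TBSCl/imidazole (CH2Cl2, 0 °C) silylates the primary hydroxyl to (1R,5S)-5-{[(tert-butyldimethylsilyl)oxy]methyl}-4,6,6-trimethylcyclohex-3-en-1-ol F4. Isovaleryl chloride/pyridine/DMAP gives (1R,5S)-5-{[(tert-butyldimethylsilyl)oxy]methyl}-4,6,6-trimethylcyclohex-3-en-1-yl 3-methylbutanoate F5. HF·pyridine (THF, 0 °C) gives (1R,5S)-5-(hydroxymethyl)-4,6,6-trimethylcyclohex-3-en-1-yl 3-methylbutanoate F6. Mitsunobu etherification of F6 with 7-hydroxycoumarin (PPh3, DIAD, THF, 0→23 °C) comes back to the route at 13.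

**Further compounds**

F1 | step 5 | (5R)-3-bromo-5-[(2Z)-3-iodobut-2-en-1-yl]-4,4-dimethyloxolan-2-one | C/C(I)=C/C[C@H]1OC(=O)C(Br)C1(C)C
F2 | step 4 | (5R)-5-(3,3-dibromoprop-2-en-1-yl)-4,4-dimethyloxolan-2-one | BrC(Br)=CC[C@H]1OC(=O)CC1(C)C
F3 | step 4 | (5R)-5-[(2Z)-3-bromobut-2-en-1-yl]-4,4-dimethyloxolan-2-one | C/C(Br)=C/C[C@H]1OC(=O)CC1(C)C
F4 | step 7 | (1R,5S)-5-{[(tert-butyldimethylsilyl)oxy]methyl}-4,6,6-trimethylcyclohex-3-en-1-ol | CC1=CC[C@@H](O)C(C)(C)[C@H]1CO[Si](C)(C)C(C)(C)C
F5 | step 7 | (1R,5S)-5-{[(tert-butyldimethylsilyl)oxy]methyl}-4,6,6-trimethylcyclohex-3-en-1-yl 3-methylbutanoate | CC1=CC[C@@H](OC(=O)CC(C)C)C(C)(C)[C@H]1CO[Si](C)(C)C(C)(C)C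
F6 | step 7 | (1R,5S)-5-(hydroxymethyl)-4,6,6-trimethylcyclohex-3-en-1-yl 3-methylbutanoate | CC1=CC[C@@H](OC(=O)CC(C)C)C(C)(C)[C@H]1CO
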